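The easy step was a logarithm: take the ratio of two readings of free monomer, take its logarithm, divide by the hours between them, and you have the rate at which free monomer shrinks, per unit of itself.

in all of them: free monomer 0.015 M; initiator 0.85 mM
- green: the very flask that is asked about, followed so far
- flask: time 8.0 h

green run (percent of the free monomer charged)

| time / h | monomer in chains / % | free monomer / % |
|---|---|---|
| 0.250 | 15.7 | 77.7 |
| 0.833 | 24.4 | 58.8 |
| 1.33 | 24.9 | 48.9 |
| 2.00 | 25.7 | 41.0 |
| 3.00 | 24.3 | 32.5 |
| 4.00 | 21.5 | 26.8 |

(scatter of a reading: 0.5 percentage points)

* average number of monomer units in a chain (chains begun, living or dead) at 8.0 h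
* part of the free monomer that has reacted at 8.0 h

- the average divides the monomer in chains by the number of chains begun, living and dead together
- the earlier runs do not show the number of chains; that part of a forecast is a guess

In the green flask that rate made a ladder. Over the first 0.250 h it was 1.01 h⁻¹, and monomer in chains climbed to 15.7%. Up to 0.833 h it was lower, 0.478 h⁻¹, and monomer in chains reached 24.4%. Monomer in chains then read no higher than 25.7% up to 2.00 h, while free monomer fell from 58.8% to 41.0%, so monomer was leaving by a road these readings do not show. From 2.00 h to 3.00 h the rate was 0.232 h⁻¹.

I froze the last rung, from 3.00 h to 4.00 h, as the late rate, a pseudo-first-order constant for free monomer: 0.193 h⁻¹, lower than each rung before it. It is a reading, its two points good to 0.5 percentage points each. Over the remaining 4.00 h that rate keeps 46.2% of the 26.8% of free monomer last read, so I expected 12.4% left at 8.0 h and 87.6% reacted. I made no figure for the average chain, since the readings do not show the number of chains.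

The forecast put the reacted part lower than mine, at 82% (78% to 86%), and the average at 1.8 (1.2 to 3.2), saying “That count is a guess”.

The flask gave 87.6% reacted and an average of 3.08 units per chain begun.

    living end + free monomer → dead end (k = 0.0267 M⁻¹ s⁻¹)
    free monomer → uncatalysed product (k = 7.02 × 10⁻⁵ s⁻¹)
    free monomer + living end → monomer in chains + living end, rate k3*[living end]*[free monomer] (k = 0.371 M⁻¹ s⁻¹)
    free monomer + initiator → living end + monomer in chains (k = 1.59 M⁻¹ s⁻¹)
    monomer in chains + living end → free monomer + living end, rate k5*[living end] as long as [monomer in chains] is above zero (k = 0.00250 s⁻¹)

In this flask at 8.00 h, monomer in chains was being made at 0.277 of the rate it was used up, each step taken net, so more slowly than it went. Carried on from 8.0 h to 80.0 h, the late rate spans 20.0 half-lives of free monomer, and the flask left that long had reacted >99.9%.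

Run backward from the 4.00 h reading to the same flask read at 2.0 h, the late rate gives 60.6% reacted; the computed flask stood at 59.3%.

The runs were generated by integration for an exercise; scatter was added.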